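the same everywhere: substrate 0.10 M

|  | partner | protic impurity | temperature | remark | time |
|---|---|---|---|---|---|
| ochre | 0.11 M | 5 mM | 110 °C | the very flask that is asked about, followed so far |  |
| green | 0.11 M | 5 mM | 105 °C | run made earlier |  |
| flask | 0.110 M | 5.00 mM | 110 °C |  | 20 h |

- ochre (time / h: target / %): 0.833: 4; 2.50: 9; 4.00: 14; 6.00: 14; 10.0: 18; 12.0: 24
- green (time / h: target / %): 0.833: 0; 2.50: 4; 4.00: 10; 6.00: 14; 10.0: 21; 12.0: 19

(each reading ± 2 percentage points)

- ash: change nothing and wait 10 h more
- oak: at 20 h add substrate, 50.0% of the amount charged, then wait 10 h
- birch: at 20 h add partner, 50.0% of the amount charged, then wait 10 h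
- cedar: at 20 h raise the temperature by 15 K, then wait 10 h

* target, in percent of the substrate first charged, at 20 h
* what to do for the largest gain in target; "none" if nothing gains more than 2 percentage points (ash / oak / birch / cedar / none)
* target present, in percent of the substrate first charged, after oak
* target present, in percent of the substrate first charged, after birch

- additions bring no volume worth counting
- what was read earlier has a scatter of 2 percentage points, one standard deviation
- a reading or a percentage of target counts all its forms, free or not

- A small charge of protic impurity, 5.00 mM, worries me first, but taken one for one against the partner it claims 4.55% of that charge. So I set it aside and ask what the ochre run, which is the flask itself, says about the next addition.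
- My zero of the scale is clean one-to-one pairing, with the rate following the product of substrate and partner. On that scale, from the start to the last ochre reading, 24%, the product falls by a factor of 1.68.
- The readings slow more than that. The mean rate up to 4.00 h stands to the mean rate from there to 12.0 h as 2.80 to one in ochre and 2.22 to one in green, both with their scatter.
- So I suspect that something besides pairing consumes a reagent. On paper the substrate is the limiting reagent, but my bet is on the partner, with no reading of either to go on.
- I let the ochre rate fall by the same factor over the equally long stretch to 20 h. The stretch from 4.00 h to 12.0 h gained 10 percentage points, so I expect 3.6 points more and commit to 27.6%.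
- That makes 0.251 the partner yield, moles of target present per mole of partner charged, where clean pairing with all the substrate used gives 0.909.
- If added partner returns the same yield, birch gains 14 points and reaches 41.4%. Oak adds substrate to a flask I suppose short of partner, so I put it near ash. Cedar I cannot rate, as ochre and green swap places between 10.0 h and 12.0 h. I choose birch.
- The forecast says 34% (29% to 40%), 49% after oak, 49% after birch, and picks cedar, in its words “only a narrow preference for cedar”.
- The flask gives 23.3%, 24.5% after oak and 36.3% after birch, and the best option is birch, which gains 13 points.

    partner + intermediate → target (k = 5.30 × 10⁻⁴ /M/s, Ea = 97.0 kJ/mol)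
    partner → decomposed reagent (k = 7.20 × 10⁻⁵ /s, Ea = 116 kJ/mol)
    partner + target ⇌ idle adduct, settled at all times (K = 240 /M, ΔH = −6.00 kJ/mol)
    2 intermediate → homo product (k = 7.30 × 10⁻⁶ /M/s, Ea = 115 kJ/mol)
    substrate → intermediate (k = 9.80 × 10⁻⁵ /s, Ea = 120 kJ/mol)
    partner + protic impurity → quenched reagent (k = 0.00120 /M/s, Ea = 81.0 kJ/mol)
    (constants at 110 °C)

- In the flask the partner's half-life by decomposition is 2.7 h at 1.96 h, and at 20.0 h partner still goes to decomposed reagent 1.9 times as fast as to target. By then 0.89% of its charge is left unbound, while 71.8% of the substrate stands as intermediate. The partner yield of the flask is 0.212 against my 0.251, and the partner added in birch returns 0.238. For a neighbour flask charged with 0.066 M of partner, 0.251 gives 16.5%, and that flask holds 14.8%.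

The numbers in the tables come from a simulation for an exercise; scatter was added.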